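**Retrosynthetic overview**
1. The plan rests on ring A, where every carbon is substituted. Prenyl-bearing C8 is flanked by the oxygens on C7 and C8a (a 2-alkylresorcinol unit), C6 holds the single OMe, C5 holds a third oxygen, and C4a is the only carbon that needs a C–C bond to ring C.
2. Ring C is opened at C4–C4a (intramolecular Friedel–Crafts acylation) and at O1–C2 (Mitsunobu inversion of an (R)-β-hydroxy ester, which supplies (2S) and ring B).
3. Ring A is cut at C7–C8, C4a–C8a and C6–C7. This is a Danheiser benzannulation of 3-ethoxy-4-methoxycyclobutenone with the prenyl-substituted triisopropylsiloxyalkyne, and it gives C7–OH, C8a–OSi and C5–OEt as three distinguishable oxygens and leaves C4a–H.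
4. The cyclobutenone comes from methoxyketene and ethoxyacetylene. The siloxyalkyne comes from ethyl 4-methylpent-3-enoate by Kowalski ynolate formation and O-silylation.
5. Ring order: ring A (step 3), then ring C (step 8); ring B is carried in with the hydroxy ester.

Key step: step 3

Remark: the stereocentre of the target SMILES is read as (2S). Flavanone numbering (O1, C2–C4, C4a, C5–C8, C8a) is used for the corresponding atoms of every precursor.

**Step 1**
Reactants: 1 methoxyacetyl chloride; 2 ethoxyacetylene
Product: 4 3-ethoxy-4-methoxycyclobut-2-en-1-one (racemic), via methoxyketene 3 (not isolated)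
Conditions: 1 added slowly to 2 (2 equiv, hexanes solution) and Et3N (1.2 equiv), Et2O, 0 °C → rt
Reagents that add atoms: none
Why: Ketene–alkyne [2+2] cycloaddition: Et3N dehydrochlorinates 1 to the alkoxyketene, the unsubstituted nucleophilic carbon of the ynol ether bonds to the ketene carbonyl carbon, so ethoxy ends at C3 and methoxy at C4, and the single stereocentre forms as a racemate that step 3 erases.

**Step 2**
Reactants: 5 ethyl 4-methylpent-3-enoate
Product: 8 triisopropyl[(5-methylhex-4-en-1-yn-1-yl)oxy]silane, via lithium dibromoenolate 6 (not isolated), via lithium ynolate 7 (not isolated)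
Conditions: CH2Br2, lithium 2,2,6,6-tetramethylpiperidide (2.2 equiv), THF, −78 °C, then 5; n-BuLi, −78 °C → rt; TIPSOTf, −78 → 0 °C
Reagents that add atoms: dibromomethane BrCBr; triisopropylsilyl trifluoromethanesulfonate CC(C)[Si](C(C)C)(C(C)C)OS(=O)(=O)C(F)(F)F
Why: Kowalski ester homologation stopped at the ynolate: LiCHBr2 adds to the ester carbonyl at −78 °C faster than it enolises the β,γ-unsaturated ester, bromine–lithium exchange on dibromoenolate 6 triggers the 1,2-shift of the prenyl group to ynolate 7, and the bulky silyl triflate silylates 7 on oxygen rather than carbon.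

**Step 3**
Reactants: 4 3-ethoxy-4-methoxycyclobut-2-en-1-one; 8 triisopropyl[(5-methylhex-4-en-1-yn-1-yl)oxy]silane
Product: 13 5-ethoxy-6-methoxy-2-(3-methylbut-2-en-1-yl)-3-[(triisopropylsilyl)oxy]phenol, via vinylketene 9 (not isolated), via vinylcyclobutenone 10 (not isolated), via dienylketene 11 (not isolated), via cyclohexadienone 12 (not isolated)
Conditions: 8 (1.3 equiv), toluene (0.5 M), argon, sealed tube, 80 °C, then 110 °C
Reagents that add atoms: none
Why: Heating cleaves the C1–C4 bond of 4 in a conrotatory 4π-electrocyclic opening in which the donor methoxy turns outward, giving vinylketene 9, whose ketene C=C adds to the ynol silyl ether 8 in a [2+2] cycloaddition that forms C7–C8 and C4a–C8a (10). A second, reversible 4π opening of 10 gives dienylketene 11, and the isomer with ketene and alkoxyvinyl arm cis on the central double bond closes ring A by thermally allowed disrotatory 6π-electrocyclisation (C6–C7) to dienone 12, which enolises irreversibly to phenol 13. The closest known reaction type is this one itself, the Danheiser benzannulation of cyclobutenones with trialkylsiloxyalkynes, the established entry to 2-alkylresorcinol monosilyl ethers, and a donor at C4 of a cyclobutenone is known to ease the ring opening. No lasting stereocentre is created, because the sp3 carbons of 4, 10 and 12 all become aromatic carbons, so racemic 4 serves. The step needs regiocontrol in the [2+2] event, and the polarisation of the partners secures it: the alkyne carbon β to the siloxy oxygen (the prenyl-bearing one) is the nucleophilic terminus and bonds to the electrophilic ketene carbonyl carbon, which puts prenyl between C7–OH and C8a–OTIPS, methoxy on C6, ethoxy on C5 and hydrogen on C4a. It also needs chemoselectivity for the alkyne over the prenyl alkene, which the far higher ketenophilicity of the electron-rich ynol ether provides, while an intramolecular ketene–alkene addition through the one-carbon tether would be prohibitively strained.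

**Step 4**
Reactants: 13 5-ethoxy-6-methoxy-2-(3-methylbut-2-en-1-yl)-3-[(triisopropylsilyl)oxy]phenol
Product: 14 [5-ethoxy-4-methoxy-3-(methoxymethoxy)-2-(3-methylbut-2-en-1-yl)phenoxy]triisopropylsilane
Conditions: MOMCl, i-Pr2NEt, CH2Cl2, 0 °C → rt
Reagents that add atoms: chloromethyl methyl ether COCCl
Why: O-alkylation of the only free phenol (C7–OH) with the very reactive α-chloro ether under amine base is a standard acetal protection that tolerates the crowded site, the aryl silyl ether and the alkene.

**Step 5**
Reactants: 14 [5-ethoxy-4-methoxy-3-(methoxymethoxy)-2-(3-methylbut-2-en-1-yl)phenoxy]triisopropylsilane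
Product: 15 5-ethoxy-4-methoxy-3-(methoxymethoxy)-2-(3-methylbut-2-en-1-yl)phenol
Conditions: TBAF (1.1 equiv), AcOH (1.1 equiv), THF, 0 °C → rt
Reagents that add atoms: none
Why: Fluoride-driven desilylation of an aryl silyl ether (strong Si–F bond, aryloxide leaving group) proceeds under buffered conditions that leave the MOM acetal, the alkyl ethers and the prenyl group untouched and expose only C8a–OH.

**Step 6**
Reactants: 15 5-ethoxy-4-methoxy-3-(methoxymethoxy)-2-(3-methylbut-2-en-1-yl)phenol; 16 ethyl (R)-3-hydroxy-3-phenylpropanoate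
Product: 18 ethyl (3S)-3-[5-ethoxy-4-methoxy-3-(methoxymethoxy)-2-(3-methylbut-2-en-1-yl)phenoxy]-3-phenylpropanoate, via alkoxyphosphonium ion 17 (not isolated)
Conditions: 16 (1.5 equiv), PPh3, DIAD, toluene, 0 °C → rt
Reagents that add atoms: none
Why: Mitsunobu etherification: the aryloxide of 15 displaces triphenylphosphine oxide from 17 by SN2 with inversion, so the (R)-carbinol becomes (S)-C2, the β-ester group disfavouring benzylic ionisation, and excess 16 offsets loss by β-elimination.

**Step 7**
Reactants: 18 ethyl (3S)-3-[5-ethoxy-4-methoxy-3-(methoxymethoxy)-2-(3-methylbut-2-en-1-yl)phenoxy]-3-phenylpropanoate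
Product: 20 (3S)-3-[5-ethoxy-4-methoxy-3-(methoxymethoxy)-2-(3-methylbut-2-en-1-yl)phenoxy]-3-phenylpropanoic acid, via lithium carboxylate 19 (not isolated)
Conditions: LiOH·H2O, THF–H2O, 0 °C → rt; then cold 0.5 M HCl to pH 4
Reagents that add atoms: lithium hydroxide [Li+].[OH-]
Why: Ester saponification by acyl–oxygen cleavage; the stereocentre is β to the carbonyl and cannot epimerise by enolisation, and the low temperature keeps hydrolysis ahead of E1cB loss of the aryloxide.

**Step 8**
Reactants: 20 (3S)-3-[5-ethoxy-4-methoxy-3-(methoxymethoxy)-2-(3-methylbut-2-en-1-yl)phenoxy]-3-phenylpropanoic acid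
Product: 22 (2S)-5-ethoxy-6-methoxy-7-(methoxymethoxy)-8-(3-methylbut-2-en-1-yl)-2-phenylchroman-4-one, via mixed trifluoroacetic anhydride 21 (not isolated)
Conditions: (CF3CO)2O (1.3 equiv), CH2Cl2, 0 °C → rt
Reagents that add atoms: none
Why: Intramolecular Friedel–Crafts acylation through the acyl trifluoroacetate: C4a is the only unsubstituted ring A carbon and is ortho to two alkoxy groups and para to a third, so the six-membered ring C should close without a Lewis acid, under conditions mild enough for the MOM acetal, the prenyl alkene and the benzylic C2–O bond.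

**Step 9**
Reactants: 22 (2S)-5-ethoxy-6-methoxy-7-(methoxymethoxy)-8-(3-methylbut-2-en-1-yl)-2-phenylchroman-4-one
Product: 24 agrandol [(2S)-5,7-dihydroxy-6-methoxy-8-(3-methylbut-2-en-1-yl)-2-phenylchroman-4-one], via bis(dichloroboryl) ether 23 (not isolated)
Conditions: BCl3 (2.5–3 equiv, 1 M in CH2Cl2), CH2Cl2, −78 → 0 °C; poured into ice-cold pH 7 phosphate buffer
Reagents that add atoms: none
Why: Chelation-directed ether cleavage with BCl3: boron held between C4=O and the peri C5 oxygen activates the ethyl group for chloride attack and the acetal at C7 is cleaved as well, whereas the unchelated C6 methyl ether reacts more slowly, no protic acid is present before the buffered quench so that the prenyl group is spared, and the low temperature avoids ring opening at C2.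

**Compound list**
1 | methoxyacetyl chloride | COCC(=O)Cl | starting material
2 | ethoxyacetylene | CCOC#C | starting material
3 | methoxyketene | COC=C=O | intermediate
4 | 3-ethoxy-4-methoxycyclobut-2-en-1-one (racemic) | CCOC1=CC(=O)C1OC | intermediate
5 | ethyl 4-methylpent-3-enoate | CCOC(=O)CC=C(C)C | starting material
6 | lithium 1,1-dibromo-5-methylhexa-1,4-dien-2-olate | [Li+].[O-]C(CC=C(C)C)=C(Br)Br | intermediate
7 | lithium 5-methylhex-4-en-1-yn-1-olate | [Li+].[O-]C#CCC=C(C)C | intermediate
8 | triisopropyl[(5-methylhex-4-en-1-yn-1-yl)oxy]silane | CC(C)=CCC#CO[Si](C(C)C)(C(C)C)C(C)C | intermediate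
9 | (Z)-3-ethoxy-4-methoxybuta-1,3-dien-1-one | O=C=C/C(OCC)=C/OC | intermediate
10 | 4-[(Z)-1-ethoxy-2-methoxyethenyl]-2-(3-methylbut-2-en-1-yl)-3-[(triisopropylsilyl)oxy]cyclobut-2-en-1-one (racemic) | O=C1C(CC=C(C)C)=C(O[Si](C(C)C)(C(C)C)C(C)C)C1/C(OCC)=C/OC | intermediate
11 | (3E,5Z)-5-ethoxy-6-methoxy-2-(3-methylbut-2-en-1-yl)-3-[(triisopropylsilyl)oxy]hexa-1,3,5-trien-1-one | O=C=C(CC=C(C)C)/C(O[Si](C(C)C)(C(C)C)C(C)C)=C\C(OCC)=C\OC | intermediate
12 | 5-ethoxy-6-methoxy-2-(3-methylbut-2-en-1-yl)-3-[(triisopropylsilyl)oxy]cyclohexa-2,4-dien-1-one (racemic) | O=C1C(CC=C(C)C)=C(O[Si](C(C)C)(C(C)C)C(C)C)C=C(OCC)C1OC | intermediate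
13 | 5-ethoxy-6-methoxy-2-(3-methylbut-2-en-1-yl)-3-[(triisopropylsilyl)oxy]phenol | CCOc1cc(O[Si](C(C)C)(C(C)C)C(C)C)c(CC=C(C)C)c(O)c1OC | intermediate
14 | [5-ethoxy-4-methoxy-3-(methoxymethoxy)-2-(3-methylbut-2-en-1-yl)phenoxy]triisopropylsilane | CCOc1cc(O[Si](C(C)C)(C(C)C)C(C)C)c(CC=C(C)C)c(OCOC)c1OC | intermediate
15 | 5-ethoxy-4-methoxy-3-(methoxymethoxy)-2-(3-methylbut-2-en-1-yl)phenol | CCOc1cc(O)c(CC=C(C)C)c(OCOC)c1OC | intermediate
16 | ethyl (R)-3-hydroxy-3-phenylpropanoate | CCOC(=O)C[C@H](c1ccccc1)O | starting material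
17 | [(1R)-3-ethoxy-3-oxo-1-phenylpropoxy]triphenylphosphonium ion | CCOC(=O)C[C@H](c1ccccc1)O[P+](c1ccccc1)(c1ccccc1)c1ccccc1 | intermediate
18 | ethyl (3S)-3-[5-ethoxy-4-methoxy-3-(methoxymethoxy)-2-(3-methylbut-2-en-1-yl)phenoxy]-3-phenylpropanoate | CCOC(=O)C[C@@H](c1ccccc1)Oc1cc(OCC)c(OC)c(OCOC)c1CC=C(C)C | intermediate
19 | lithium (3S)-3-[5-ethoxy-4-methoxy-3-(methoxymethoxy)-2-(3-methylbut-2-en-1-yl)phenoxy]-3-phenylpropanoate | [Li+].[O-]C(=O)C[C@@H](c1ccccc1)Oc1cc(OCC)c(OC)c(OCOC)c1CC=C(C)C | intermediate
20 | (3S)-3-[5-ethoxy-4-methoxy-3-(methoxymethoxy)-2-(3-methylbut-2-en-1-yl)phenoxy]-3-phenylpropanoic acid | OC(=O)C[C@@H](c1ccccc1)Oc1cc(OCC)c(OC)c(OCOC)c1CC=C(C)C | intermediate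
21 | mixed anhydride of 20 and trifluoroacetic acid | FC(F)(F)C(=O)OC(=O)C[C@@H](c1ccccc1)Oc1cc(OCC)c(OC)c(OCOC)c1CC=C(C)C | intermediate
22 | (2S)-5-ethoxy-6-methoxy-7-(methoxymethoxy)-8-(3-methylbut-2-en-1-yl)-2-phenylchroman-4-one | CCOc1c(OC)c(OCOC)c(CC=C(C)C)c2c1C(=O)C[C@@H](c1ccccc1)O2 | intermediate
23 | (2S)-5,7-bis(dichloroboryloxy)-6-methoxy-8-(3-methylbut-2-en-1-yl)-2-phenylchroman-4-one | COc1c(OB(Cl)Cl)c(CC=C(C)C)c2c(c1OB(Cl)Cl)C(=O)C[C@@H](c1ccccc1)O2 | intermediate
24 | agrandol, (2S)-5,7-dihydroxy-6-methoxy-8-(3-methylbut-2-en-1-yl)-2-phenylchroman-4-one | COc1c(O)c(CC=C(C)C)c2c(c1O)C(=O)C[C@@H](c1ccccc1)O2 | target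

**Step count**
Total steps: 9. Longest linear sequence: 8 steps (step 1 or step 2, then steps 3 to 9).

**Steps most likely to fail**

1. **Step 3.**
 - Risk: the vinylogous-ester character of 4 may retard the first ring opening. At the temperature then required, the donor-rich vinylketene may oligomerise, the cascade may stall before the second ring opening, or the product phenol may be O-acylated by ketene.
 - Fallback: the same vinylketene is generated at room temperature by photochemical Wolff rearrangement (the diazo ketone variant of the benzannulation). This fallback sets out from 8, and the partner is built from commercial ethyl ethoxyacetate.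
 - Partner synthesis: Claisen formylation (HCO2Et, NaH, THF) should give the sodium enolate of ethyl 2-ethoxy-3-oxopropanoate F1. O-methylation with Me2SO4 should give ethyl (Z)-2-ethoxy-3-methoxyprop-2-enoate F2, with methoxy trans to the ester as the preferred geometry. Saponification (LiOH, then acid) should give (Z)-2-ethoxy-3-methoxyprop-2-enoic acid F3. (COCl)2 with catalytic DMF should give (Z)-2-ethoxy-3-methoxyprop-2-enoyl chloride F4. Acylation of excess CH2N2 (Et2O, 0 °C) should give (Z)-1-diazo-3-ethoxy-4-methoxybut-3-en-2-one F5.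
 - Return to the route: irradiation of F5 with 8 (medium-pressure mercury lamp, Vycor filter, CH2Cl2, rt) should expel nitrogen and deliver 9, which is trapped as 10. Brief heating in toluene then carries 10 through 11 and 12, and the route is rejoined at 13.

2. **Step 6.**
 - Risk: the phosphonium-activated alcohol may undergo β-elimination, since its α-hydrogens are acidified by the ester. Attack by the hindered and weakly acidic phenol may be sluggish. Partial ionisation at the benzylic carbon would erode enantiopurity.
 - Fallback: a three-carbon unit at the alcohol oxidation level, which has no acidic α-hydrogens. This fallback sets out from 15.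
 - Sequence: commercial (R)-1-phenylpropane-1,3-diol is silylated at the primary hydroxyl (TBSCl, imidazole, CH2Cl2, 0 °C) to (R)-3-[(tert-butyldimethylsilyl)oxy]-1-phenylpropan-1-ol F6. Mitsunobu coupling with 15 (PPh3, DIAD, toluene) should give, with inversion, the (S)-aryl ether tert-butyl{(3S)-3-[5-ethoxy-4-methoxy-3-(methoxymethoxy)-2-(3-methylbut-2-en-1-yl)phenoxy]-3-phenylpropoxy}dimethylsilane F7. TBAF should release (3S)-3-[5-ethoxy-4-methoxy-3-(methoxymethoxy)-2-(3-methylbut-2-en-1-yl)phenoxy]-3-phenylpropan-1-ol F8.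
 - Return to the route: TEMPO with PhI(OAc)2 in MeCN–H2O should oxidise F8 through the unisolated (3S)-3-[5-ethoxy-4-methoxy-3-(methoxymethoxy)-2-(3-methylbut-2-en-1-yl)phenoxy]-3-phenylpropanal F9 to the acid. The route is rejoined at 20, so the saponification of step 7 is bypassed as well.

3. **Step 9.**
 - Risk: acid liberated by adventitious moisture or at the quench may protonate the prenyl alkene, leading to hydrochlorination or to ring closure of the C7 oxygen onto the side chain. The electrophile released from the acetal may alkylate the alkene under Lewis acid activation. The crowded C6 methyl ether may be cleaved through chelation to a neighbouring aryloxyboron group. Reversible opening of ring C would racemise C2.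
 - Fallback: a boron-free, two-stage unmasking that sets out from 22.
 - Sequence: acetal exchange (catalytic p-TsOH, MeOH, gentle warming), a deprotection routinely tolerated by ortho-prenylphenols, should give (2S)-5-ethoxy-7-hydroxy-6-methoxy-8-(3-methylbut-2-en-1-yl)-2-phenylchroman-4-one F10.
 - Return to the route: MgI2·OEt2 in THF (warm) then forms a magnesium chelate between C4=O and the C5 oxygen, and iodide removes only the peri ethyl group by SN2. This is a nucleophilic dealkylation of the kind used on 5-O-alkyl-8-prenylflavanones without damage to the side chain. The route is rejoined at 24.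

**Further compounds**
F1 | step 3 | sodium enolate of ethyl 2-ethoxy-3-oxopropanoate | [Na+].[O-]C=C(OCC)C(=O)OCC
F2 | step 3 | ethyl (Z)-2-ethoxy-3-methoxyprop-2-enoate | CCOC(=O)/C(OCC)=C/OC
F3 | step 3 | (Z)-2-ethoxy-3-methoxyprop-2-enoic acid | OC(=O)/C(OCC)=C/OC
F4 | step 3 | (Z)-2-ethoxy-3-methoxyprop-2-enoyl chloride | ClC(=O)/C(OCC)=C/OC
F5 | step 3 | (Z)-1-diazo-3-ethoxy-4-methoxybut-3-en-2-one | [N-]=[N+]=CC(=O)/C(OCC)=C/OC
F6 | step 6 | (R)-3-[(tert-butyldimethylsilyl)oxy]-1-phenylpropan-1-ol | CC(C)(C)[Si](C)(C)OCC[C@H](c1ccccc1)O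
F7 | step 6 | tert-butyl{(3S)-3-[5-ethoxy-4-methoxy-3-(methoxymethoxy)-2-(3-methylbut-2-en-1-yl)phenoxy]-3-phenylpropoxy}dimethylsilane | CC(C)(C)[Si](C)(C)OCC[C@@H](c1ccccc1)Oc1cc(OCC)c(OC)c(OCOC)c1CC=C(C)C
F8 | step 6 | (3S)-3-[5-ethoxy-4-methoxy-3-(methoxymethoxy)-2-(3-methylbut-2-en-1-yl)phenoxy]-3-phenylpropan-1-ol | OCC[C@@H](c1ccccc1)Oc1cc(OCC)c(OC)c(OCOC)c1CC=C(C)C
F9 | step 6 | (3S)-3-[5-ethoxy-4-methoxy-3-(methoxymethoxy)-2-(3-methylbut-2-en-1-yl)phenoxy]-3-phenylpropanal | O=CC[C@@H](c1ccccc1)Oc1cc(OCC)c(OC)c(OCOC)c1CC=C(C)C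
F10 | step 9 | (2S)-5-ethoxy-7-hydroxy-6-methoxy-8-(3-methylbut-2-en-1-yl)-2-phenylchroman-4-one | CCOc1c(OC)c(O)c(CC=C(C)C)c2c1C(=O)C[C@@H](c1ccccc1)O2
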